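## Structural features

The target is an alkyl aryl ether: O7 of a 6,8-dimethoxycoumarin is bonded to the C11 methylene on C9 of a drimane-type trans-decalin (ring A: C1–C5 and C10; ring B: C5–C10). Ring A carries the gem-dimethyl carbon C4 and, next to it, the axial 3α-isovalerate. Ring B carries the C6 ketone conjugated with the C7=C8 alkene, which bears the C12 methyl group. C9, C10 and C5 are contiguous stereocentres: C10 is quaternary, H5 is anti to its methyl group, and C11 is also anti to it (the 9-epi series). C3 is separated from them by C4, and the configuration is (3R,5R,9R,10R). The fragile points are: C9–H, a vinylogous α-hydrogen whose removal expels the aryloxide from C11; C5–H, which is epimerisable through the C6 enol; the coumarin lactone, which does not survive hydroxide, hydride or organometallic reagents; and the hindered ester. The real difficulty is the absolute configuration of the quaternary C10 with three further centres on a congested decalin, together with the hindered and elimination-prone C9–C11–O array. The key step uses the fact that ring A, with its C3 oxygen and quaternary C10, is a masked 4,4-disubstituted cyclohexa-2,5-dienone (C1=C2–C3(=O)–C4=C5) whose β-carbon C5 lies one bond from the C6 carbonyl carbon. C5–C6 can therefore be formed by conjugate addition of a C6 acyl anion equivalent, which closes ring B and selects one of two enantiotopic enone arms.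

## Logic of the disconnections

27 to 25. The C7=C8 double bond is removed first. In 27 it makes C9–H acidic and the C11 aryloxide a leaving group; in 25 neither is activated. This lets every basic or nucleophilic operation sit before the sensitive array exists. The forward step must dehydrogenate under neutral conditions and only towards C7–C8; C5 has no β-hydrogen, so no other direction exists.

25 to 23 and 24. The C11–O(aryl) bond is cut. This is the convergent point: 24 enters once, intact, and never meets hydride or organometallic reagents. What remains is a C15 terpenoid alcohol. The forward step needs substitution at a β-branched primary carbon by a phenol flanked by two methoxy groups, without enolising the ketone.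

23 to 22 to 20. The O–benzyl bond and the C8–C12 bond are cut; C12 is a methyl nucleophile delivered to the β-carbon of an enone. The C8 configuration need not be controlled because the centre becomes trigonal again. The forward step must add next to the substituted C9 and spare the ester.

20 to 19 to 18. The C9–C11 bond is cut. C9 is the γ-carbon of the 7-en-6-one, and because C8 is still unsubstituted it is the only γ-carbon; this is why C11 is attached before C12. Attack anti to the C10 methyl sets C9. The forward step needs enolisation towards C9 (not C5) and γ- rather than α-attack.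

18 to 17. The C7=C8 unsaturation is removed, leaving ring B as a plain cyclohexanone. Regiochemistry is fixed by the absence of any alternative.

17 to 15. C5 is inverted and C6 is masked as its ketal. The ring-forming step can only give the cis fusion, so a correction is unavoidable. It is placed after the 3α-ester is in position because that group destabilises the cis isomer. The forward step must enolise the hindered C5 without harming the ester.

15 to 14 to 13. The ester C–O bond and the C3–H bond are cut. Hydride must arrive on the face of C3 that carries the C10 methyl group.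

13 to 12 to 11 to 10. The C1–C2 hydrogens, the two C4–CH3 bonds and the C6 ketal are removed in turn. With C6 masked, C4 is the only enolisable carbon of the ring A enone, so double methylation is unambiguous. This returns to the C11 enedione 10 with two stereocentres.

10 to 9. The C5–C6 bond is cut: ring B opens, both stereocentres vanish and the precursor is achiral. The forward step must reverse the polarity of the aldehyde carbon, choose between two enantiotopic β-carbons, and close a six-membered ring from an enolisable aldehyde.

9 to 8 to 7. The aldehyde oxygen is traced back to a terminal alkene carrying one extra carbon, and the second ring double bond to a cyclohexenone. Both forward steps are chemoselective oxidations.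

7 to 4 and 5; 4 to 1 and 2. The C10–C1 bond and the C4=C5 bond (annulation) and then the C8–C9 bond (conjugate addition) are cut. This reaches four commercial materials: 1, 2, 5 and, later, 24.

## Other disconnections considered

Alternative 1: The cut runs through C5–C10 and C8–C9, so both rings open to the acyclic triene A1. Its (Z)-enoyl oxazolidinone (C11, C9, C10) is the dienophile and its 6-silyloxy diene (C5–C8, C12 already on C8) is the diene. In the forward step Me2AlCl chelates the acyl oxazolidinone and an intramolecular Diels–Alder reaction closes rings A and B together, giving the cis-fused silyl enol ether A2.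
- In its favour: C5, C8, C9 and C10 and both rings form at once. The C9/C10 relationship follows stereospecifically from the alkene geometry, not from a facial preference. C11, C12, the gem-dimethyl group and the C3 ester are all present before cyclisation. The enol ether of A2 is one oxidation from the 7-en-6-one.
- Against it here: a β,β-disubstituted dienophile must create the quaternary C10 while the diene terminus C5 sits on the quaternary C4. This doubly hindered union may not proceed before the acid-labile silyloxy diene is lost. A1 needs three geometrically defined alkenes and a separately made C3 stereocentre with which the auxiliary must cooperate. The endo adduct is cis-fused, so C5 still has to be inverted.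
- Comparison: on structure the alternative is better, because no late C–C bond has to be made at C9. On C5 it is equal, since both plans give the cis fusion first. On mechanism, a concerted cycloaddition is at least as predictable in facial selectivity but asks more of reactivity. On step economy the phase after A2 is shorter, but A1 should cost about as many steps as the route to 17, so the totals are expected to be similar, and the auxiliary is stoichiometric.

Alternative 2: The cut is the single bond C1–C10. Ring B, with its C8 methyl stereocentre taken from the chiral pool, is kept as a cyclohexenone (C6 carbonyl, C5=C10) that carries on C5 the chain C4–C1 ending in a primary iodide, A3. In the forward step, cathodic reduction mediated by Ni(cyclam)(ClO4)2 gives the C1 radical. It closes ring A 6-endo onto the β-carbon C10, and reduction and protonation at C5 give the trans-fused ketone A4.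
- In its favour: the trans ring fusion and the 3α-ester come out of the key step without correction. C12 is present from the start. A radical suits the formation of a quaternary centre, and no tin reagent is needed.
- Against it here: the configuration of C10 must be relayed from C3 and from the C8 methyl group. Neither is adjacent, and the C8 centre is later destroyed. A3 requires the quaternary C4 to be bonded to the α-carbon of an enone. A4 lacks C11 and the C7=C8 bond, and because C8 already bears its methyl group the later γ-functionalisation has two candidate γ-carbons (C9 and C12).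
- Comparison: on ring fusion and on the C3 oxygen the alternative is the better. On absolute control of C10, catalytic desymmetrisation of an achiral dienone is the safer. A4 corresponds to 17 plus C12, so the endgame is no shorter and is less regiodefined; the step counts should be close, with specialised electrochemical equipment as an extra demand.

Alternative 3: The cuts are C4–C5 and C9–C10. The whole skeleton, already bonded to the coumarin through the C11 ether, is unfolded to the (2Z,6E)-configured terminal (S)-epoxide A5. In the forward step MeAlCl2 or SnCl4 opens the epoxide, the two alkenes add in turn (ring A, then ring B), and the C8 cation loses a proton to give the 7-ene A6.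
- In its favour: it is by far the shortest approach. The aryl ether is made on an unhindered allylic carbon. The Z alkene translates directly into the α-oriented C11, the ring fusion is trans, and the epoxide fixes the absolute configuration.
- Against it here: the cation can end by several competing eliminations or by partial cyclisation. The allylic aryl ether can ionise under the Lewis acid, and the coumarin carbonyl can bind it. A6 has the 3β-alcohol, so C3 must be inverted by oxidation, hindered-hydride reduction and acylation. A6 also lacks the C6 oxygen, which calls for an allylic C–H oxidation at C6 in competition with C9–H and C12, next to an electron-rich aryl ether.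
- Comparison: on step economy, on C9 and on the ether bond the alternative is clearly the better. On ring fusion it is the equal. The chosen plan is stronger where the alternative is weakest: the C6 carbonyl is the aldehyde carbon of 9, the axial C3 oxygen comes from a ketone, and bonds are formed one at a time instead of in a cationic cascade followed by a C–H oxidation of uncertain site selectivity.

Key step: step 5

Convention: bicyclic compounds are named on the drimane skeleton with terpenoid numbering (C11 on C9, C12 on C8, C13 and C14 on C4, C15 on C10). α is the face opposite to C15, and "nor" marks absent carbons.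

Assumption: the tether of the cyclisation precursor is left unsubstituted. Any substituent on C7–C9 would make the dienone chiral and replace the catalyst-controlled choice between enantiotopic arms by a substrate-dependent one, so C11 and C12 are added after ring closure.

Step 1
Reactants: 1 but-3-en-1-ylmagnesium bromide; 2 methacrolein (2-methylprop-2-enal)
Product: 4 2-methylhept-6-enal (racemic), via silyl enol ether 3 (not isolated)
Conditions: CuBr·SMe2 (5 mol %), TMSCl, DMPU, THF, –78 °C; then 1 M HCl
Reagents that add atoms: none
Why: Copper-catalysed, chlorosilane-accelerated conjugate addition of the organomagnesium reagent to the enal gives 3, which is hydrolysed on work-up to the α-methyl aldehyde; its stereocentre is of no consequence because this carbon (the future C10) becomes part of an achiral dienone.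

Step 2
Reactants: 4 2-methylhept-6-enal; 5 methyl vinyl ketone
Product: 7 4-methyl-4-(pent-4-en-1-yl)cyclohex-2-en-1-one (racemic), via Michael adduct 6 (not isolated)
Conditions: H2SO4 (cat.), PhMe, 45 °C, then reflux with azeotropic removal of water
Reagents that add atoms: none
Why: Acid-catalysed Robinson annulation: the enol of the α-branched aldehyde adds to 5 (Michael addition), and the methyl ketone of 6 condenses onto the aldehyde (aldol, dehydration) to give the 4,4-disubstituted cyclohexenone.

Step 3
Reactants: 7 4-methyl-4-(pent-4-en-1-yl)cyclohex-2-en-1-one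
Product: 8 4-methyl-4-(pent-4-en-1-yl)cyclohexa-2,5-dien-1-one
Conditions: DDQ, 1,4-dioxane, 100 °C
Reagents that add atoms: none
Why: Quinone dehydrogenation of a 4,4-disubstituted cyclohexenone through its enol gives the cross-conjugated dienone; the quaternary carbon blocks aromatisation, the isolated terminal alkene is inert, and the two enone arms become enantiotopic.

Step 4
Reactants: 8 4-methyl-4-(pent-4-en-1-yl)cyclohexa-2,5-dien-1-one
Product: 9 4-(1-methyl-4-oxocyclohexa-2,5-dien-1-yl)butanal
Conditions: O3, CH2Cl2/MeOH, –78 °C (dye-indicated end point); then Me2S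
Reagents that add atoms: ozone, [O-][O+]=O
Why: Ozonolysis with reductive work-up; the monosubstituted alkene is far more electron-rich than the cross-conjugated dienone alkenes and is consumed first when ozone is dosed to an indicator end point.

Step 5
Reactants: 9 4-(1-methyl-4-oxocyclohexa-2,5-dien-1-yl)butanal
Product: 10 (4aS,8aR)-4a-methyl-3,4,4a,8a-tetrahydronaphthalene-1,7(2H,8H)-dione (cis-fused 5β-H-11,12,13,14-tetranordrim-1-ene-3,6-dione)
Conditions: aminoindanol-derived N-C6F5 triazolium tetrafluoroborate (10 mol %), KN(SiMe3)2 (9 mol %), PhMe (0.02 M), 23 °C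
Reagents that add atoms: none
Why: The triazolium salt is deprotonated to the carbene, which adds to the aldehyde of 9; proton transfer gives the nucleophilic enaminol, an acyl anion equivalent centred on C6. This carbon adds in a conjugate sense to the dienone β-carbon C5, and collapse of the resulting alkoxide releases the C6 ketone and the carbene. The closest known reaction type is the carbene-catalysed asymmetric intramolecular Stetter desymmetrisation of 4,4-disubstituted cyclohexa-2,5-dienones. Ring B is closed in the 6-exo-trig mode through the new C5–C6 bond. C10 becomes a stereocentre because the chiral catalyst selects one of the two enantiotopic enone arms (the catalyst antipode leading to (4aS,8aR)-10 is used); C5 is set by the tether, which hangs from C10 and can reach only its own face of the ring, so the fusion is necessarily cis. The step needs carbene attack on the aldehyde and not on the dienone, which is secured by the fast, reversible aldehyde addition and by the β-carbons being flanked by the quaternary C10; it also needs 1,4- and not 1,2-addition, which is secured because only C5 lies at six-ring distance from C6. Keeping the base below the azolium loading and the solution dilute limits aldol and benzoin pathways of the enolisable aldehyde. The untouched arm keeps C3 as an enone carbonyl and leaves C4 as the only enolisable carbon of ring A for step 7.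

Step 6
Reactants: 10 (4aS,8aR)-4a-methyl-3,4,4a,8a-tetrahydronaphthalene-1,7(2H,8H)-dione
Product: 11 6,6-(ethylenedioxy)-5β-H-11,12,13,14-tetranordrim-1-en-3-one (cis-fused)
Conditions: TMSOCH2CH2OTMS, TMSOTf (5 mol %), CH2Cl2, –78 °C
Reagents that add atoms: 1,2-bis(trimethylsilyloxy)ethane, C[Si](C)(C)OCCO[Si](C)(C)C
Why: Silyl-transfer ketalisation at low temperature discriminates the saturated C6 ketone from the conjugated C3 carbonyl; masking C6 removes the acidity of C5 and C7 and preserves the C5 configuration through the basic step that follows.

Step 7
Reactants: 11 6,6-(ethylenedioxy)-5β-H-11,12,13,14-tetranordrim-1-en-3-one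
Product: 12 6,6-(ethylenedioxy)-5β-H-11,12-dinordrim-1-en-3-one (cis-fused)
Conditions: KOt-Bu, MeI, t-BuOH/THF, 0 °C to rt
Reagents that add atoms: iodomethane, CI
Why: Exhaustive α′-alkylation of the enone: the enolate can form only at C4 (C2 is vinylic and C10 carries no hydrogen), so two rounds of deprotonation and methylation install the gem-dimethyl group.

Step 8
Reactants: 12 6,6-(ethylenedioxy)-5β-H-11,12-dinordrim-1-en-3-one
Product: 13 6,6-(ethylenedioxy)-5β-H-11,12-dinordriman-3-one (cis-fused)
Conditions: H2 (1 atm), Pd/C, EtOAc, rt
Reagents that add atoms: none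
Why: Heterogeneous hydrogenation of the disubstituted C1=C2 enone alkene; ketone and ketal are inert, and the ring A alkene has to go before any organocuprate is used later.

Step 9
Reactants: 13 6,6-(ethylenedioxy)-5β-H-11,12-dinordriman-3-one
Product: 14 6,6-(ethylenedioxy)-5β-H-11,12-dinordriman-3α-ol (cis-fused)
Conditions: Li[HB(s-Bu)3], THF, –78 °C; aq. NH4Cl
Reagents that add atoms: none
Why: Reduction with a bulky trialkylborohydride: ring B and the C6 ketal hang below the α face of the cis-decalin, so hydride should arrive on the convex β face and place the oxygen α, the position that becomes axial once the ring fusion is trans; the same reagent class gives axial alcohols from 4,4-dimethyl-3-oxo terpenoids.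

Step 10
Reactants: 14 6,6-(ethylenedioxy)-5β-H-11,12-dinordriman-3α-ol
Product: 15 6,6-(ethylenedioxy)-5β-H-11,12-dinordriman-3α-yl 3-methylbutanoate (cis-fused)
Conditions: i-BuCOCl, pyridine, DMAP (cat.), CH2Cl2, 0 to 40 °C
Reagents that add atoms: 3-methylbutanoyl chloride, CC(C)CC(=O)Cl
Why: Nucleophile-catalysed acylation of the hindered secondary alcohol with the acid chloride; esterifying before C6 is unmasked prevents the 3α-hydroxyl from closing a bridged hemiketal onto C6 in the cis series.

Step 11
Reactants: 15 6,6-(ethylenedioxy)-5β-H-11,12-dinordriman-3α-yl 3-methylbutanoate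
Product: 17 6-oxo-5α-H-11,12-dinordriman-3α-yl 3-methylbutanoate (trans-fused), via cis-fused keto ester 16 (not isolated)
Conditions: 2 M HCl, THF, rt; then TsOH·H2O (cat.), PhMe, 80 °C
Reagents that add atoms: water, O
Why: Acidic hydrolysis frees the C6 ketone and acid-catalysed enolisation towards C5 then equilibrates the ring fusion. With the 3α-acyloxy group in place the cis isomer must either put C6 syn-axial to that oxygen or put the quaternary C4 axial on ring B, so the trans-decalin should dominate; protonation of the enol from the α face, away from the two β-axial methyl groups, leads to the same isomer.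

Step 12
Reactants: 17 6-oxo-5α-H-11,12-dinordriman-3α-yl 3-methylbutanoate
Product: 18 6-oxo-5α-H-11,12-dinordrim-7-en-3α-yl 3-methylbutanoate
Conditions: IBX, DMSO/PhF, 75 °C
Reagents that add atoms: none
Why: Dehydrogenation of the ketone through its enol by the pentavalent iodine reagent; desaturation can occur only towards C7–C8 because C5 has no β-hydrogen (C4 and C10 are quaternary), and no second dehydrogenation is possible.

Step 13
Reactants: 18 6-oxo-5α-H-11,12-dinordrim-7-en-3α-yl 3-methylbutanoate
Product: 19 6-(tert-butyldimethylsilyloxy)-5α-H-11,12-dinordrima-6,8-dien-3α-yl 3-methylbutanoate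
Conditions: TBSOTf, Et3N, CH2Cl2, 0 °C to rt
Reagents that add atoms: tert-butyldimethylsilyl trifluoromethanesulfonate, CC(C)(C)[Si](C)(C)OS(=O)(=O)C(F)(F)F
Why: Soft enolisation under equilibrating conditions gives the linear, γ-deprotonated silyl dienol ether; loss of H5 would give a tetrasubstituted enol ether strained against the C4 methyl groups, and with C8 unsubstituted C9 is the only γ-carbon.

Step 14
Reactants: 19 6-(tert-butyldimethylsilyloxy)-5α-H-11,12-dinordrima-6,8-dien-3α-yl 3-methylbutanoate
Product: 20 11-benzyloxy-6-oxo-5α-H,9β-H-12-nordrim-7-en-3α-yl 3-methylbutanoate (C11 on the α face)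
Conditions: BnOCH2Cl, ZnBr2 (10 mol %), CH2Cl2, –20 °C to rt
Reagents that add atoms: benzyl chloromethyl ether, ClCOCc1ccccc1
Why: Vinylogous Mukaiyama-type alkylation: the chloromethyl ether ionises to an oxocarbenium ion, which the dienol ether attacks through its γ-terminus C9, restoring the conjugated enone. Attack is axial and on the α face, anti to the axial C10 methyl on the neighbouring carbon, which sets C9 with C11 α.

Step 15
Reactants: 20 11-benzyloxy-6-oxo-5α-H,9β-H-12-nordrim-7-en-3α-yl 3-methylbutanoate
Product: 22 11-benzyloxy-6-oxo-5α-H,9β-H-driman-3α-yl 3-methylbutanoate (both C8 epimers), via silyl enol ether 21 (not isolated)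
Conditions: Me2CuLi (CuI, 2 MeLi), TMSCl, THF, –78 to –40 °C; then 1 M HCl
Reagents that add atoms: lithium dimethylcuprate, [Li+].C[Cu-]C
Why: Chlorosilane-accelerated conjugate addition of the cuprate places the methyl group on C8, and the enolate is trapped as 21 and hydrolysed on work-up. The ester is inert to the cuprate at low temperature, and the C8 configuration is immaterial because the centre becomes trigonal in step 18.

Step 16
Reactants: 22 11-benzyloxy-6-oxo-5α-H,9β-H-driman-3α-yl 3-methylbutanoate
Product: 23 11-hydroxy-6-oxo-5α-H,9β-H-driman-3α-yl 3-methylbutanoate (both C8 epimers)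
Conditions: H2 (1 atm), Pd/C, EtOAc, rt
Reagents that add atoms: none
Why: Hydrogenolysis of the benzyl ether; no alkene is present at this stage, and the hindered ketone and the ester are untouched.

Step 17
Reactants: 23 11-hydroxy-6-oxo-5α-H,9β-H-driman-3α-yl 3-methylbutanoate; 24 isofraxidin (7-hydroxy-6,8-dimethoxy-2H-chromen-2-one)
Product: 25 11-[(6,8-dimethoxy-2-oxo-2H-chromen-7-yl)oxy]-6-oxo-5α-H,9β-H-driman-3α-yl 3-methylbutanoate (both C8 epimers)
Conditions: PPh3, DIAD, THF/PhMe, 0 to 50 °C
Reagents that add atoms: none
Why: Mitsunobu etherification: the acidic phenol protonates the betaine and displaces the alkoxyphosphonium at the primary C11 (no stereocentre is involved). On the saturated ketone C9–H is not acidic, so elimination towards C9=C11 is not available, and 24 is never exposed to organometallic reagents.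

Step 18
Reactants: 25 11-[(6,8-dimethoxy-2-oxo-2H-chromen-7-yl)oxy]-6-oxo-5α-H,9β-H-driman-3α-yl 3-methylbutanoate
Product: 27 11-[(6,8-dimethoxy-2-oxo-2H-chromen-7-yl)oxy]-6-oxo-5α-H,9β-H-drim-7-en-3α-yl 3-methylbutanoate (target), via silyl enol ether 26 (not isolated)
Conditions: TMSOTf, Et3N, CH2Cl2, 0 °C; then Pd(OAc)2, MeCN, rt
Reagents that add atoms: none
Why: Saegusa–Ito oxidation: soft enolisation silylates the ketone towards C7 (C5 is tertiary and flanked by two quaternary carbons), and the divalent palladium enolate loses the C8 hydrogen by β-hydride elimination to give the C7=C8 enone. The conditions are neutral and spare the C9–H/C11–OAr array, the lactone and the ester; both C8 epimers converge on 27.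

## Compound list

1 | but-3-en-1-ylmagnesium bromide | C=CCC[Mg]Br | starting material
2 | methacrolein (2-methylprop-2-enal) | CC(=C)C=O | starting material
3 | 2-methyl-1-(trimethylsilyloxy)hepta-1,6-diene (not isolated) | C=CCCCC(C)=CO[Si](C)(C)C | intermediate
4 | 2-methylhept-6-enal (racemic) | C=CCCCC(C)C=O | intermediate
5 | methyl vinyl ketone (but-3-en-2-one) | CC(=O)C=C | starting material
6 | 2-methyl-2-(3-oxobutyl)hept-6-enal (racemic, not isolated) | C=CCCCC(C)(C=O)CCC(C)=O | intermediate
7 | 4-methyl-4-(pent-4-en-1-yl)cyclohex-2-en-1-one (racemic) | C=CCCCC1(C)CCC(=O)C=C1 | intermediate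
8 | 4-methyl-4-(pent-4-en-1-yl)cyclohexa-2,5-dien-1-one | C=CCCCC1(C)C=CC(=O)C=C1 | intermediate
9 | 4-(1-methyl-4-oxocyclohexa-2,5-dien-1-yl)butanal | CC1(CCCC=O)C=CC(=O)C=C1 | intermediate
10 | (4aS,8aR)-4a-methyl-3,4,4a,8a-tetrahydronaphthalene-1,7(2H,8H)-dione (cis-fused 5β-H-11,12,13,14-tetranordrim-1-ene-3,6-dione) | C1CCC(=O)[C@@H]2CC(=O)C=C[C@]12C | intermediate
11 | 6,6-(ethylenedioxy)-5β-H-11,12,13,14-tetranordrim-1-en-3-one (cis-fused) | C1CCC3(OCCO3)[C@@H]2CC(=O)C=C[C@]12C | intermediate
12 | 6,6-(ethylenedioxy)-5β-H-11,12-dinordrim-1-en-3-one (cis-fused) | C1CCC3(OCCO3)[C@@H]2C(C)(C)C(=O)C=C[C@]12C | intermediate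
13 | 6,6-(ethylenedioxy)-5β-H-11,12-dinordriman-3-one (cis-fused) | C1CCC3(OCCO3)[C@@H]2C(C)(C)C(=O)CC[C@]12C | intermediate
14 | 6,6-(ethylenedioxy)-5β-H-11,12-dinordriman-3α-ol (cis-fused) | C1CCC3(OCCO3)[C@@H]2C(C)(C)[C@H](O)CC[C@]12C | intermediate
15 | 6,6-(ethylenedioxy)-5β-H-11,12-dinordriman-3α-yl 3-methylbutanoate (cis-fused) | C1CCC3(OCCO3)[C@@H]2C(C)(C)[C@H](OC(=O)CC(C)C)CC[C@]12C | intermediate
16 | 6-oxo-5β-H-11,12-dinordriman-3α-yl 3-methylbutanoate (cis-fused, not isolated) | C1CCC(=O)[C@@H]2C(C)(C)[C@H](OC(=O)CC(C)C)CC[C@]12C | intermediate
17 | 6-oxo-5α-H-11,12-dinordriman-3α-yl 3-methylbutanoate (trans-fused) | C1CCC(=O)[C@H]2C(C)(C)[C@H](OC(=O)CC(C)C)CC[C@]12C | intermediate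
18 | 6-oxo-5α-H-11,12-dinordrim-7-en-3α-yl 3-methylbutanoate | C1C=CC(=O)[C@H]2C(C)(C)[C@H](OC(=O)CC(C)C)CC[C@]12C | intermediate
19 | 6-(tert-butyldimethylsilyloxy)-5α-H-11,12-dinordrima-6,8-dien-3α-yl 3-methylbutanoate | C1=CC=C(O[Si](C)(C)C(C)(C)C)[C@H]2C(C)(C)[C@H](OC(=O)CC(C)C)CC[C@]12C | intermediate
20 | 11-benzyloxy-6-oxo-5α-H,9β-H-12-nordrim-7-en-3α-yl 3-methylbutanoate (C11 α) | c1ccccc1COC[C@@H]1C=CC(=O)[C@H]2C(C)(C)[C@H](OC(=O)CC(C)C)CC[C@]12C | intermediate
21 | 11-benzyloxy-6-(trimethylsilyloxy)-5α-H,9β-H-drim-6-en-3α-yl 3-methylbutanoate (C8 open: both epimers; not isolated) | c1ccccc1COC[C@@H]1C(C)C=C(O[Si](C)(C)C)[C@H]2C(C)(C)[C@H](OC(=O)CC(C)C)CC[C@]12C | intermediate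
22 | 11-benzyloxy-6-oxo-5α-H,9β-H-driman-3α-yl 3-methylbutanoate (C8 open: both epimers) | c1ccccc1COC[C@@H]1C(C)CC(=O)[C@H]2C(C)(C)[C@H](OC(=O)CC(C)C)CC[C@]12C | intermediate
23 | 11-hydroxy-6-oxo-5α-H,9β-H-driman-3α-yl 3-methylbutanoate (C8 open: both epimers) | OC[C@@H]1C(C)CC(=O)[C@H]2C(C)(C)[C@H](OC(=O)CC(C)C)CC[C@]12C | intermediate
24 | isofraxidin (7-hydroxy-6,8-dimethoxy-2H-chromen-2-one) | COc1cc2ccc(=O)oc2c(OC)c1O | starting material
25 | 11-[(6,8-dimethoxy-2-oxo-2H-chromen-7-yl)oxy]-6-oxo-5α-H,9β-H-driman-3α-yl 3-methylbutanoate (C8 open: both epimers) | COc1cc2ccc(=O)oc2c(OC)c1OC[C@@H]1C(C)CC(=O)[C@H]2C(C)(C)[C@H](OC(=O)CC(C)C)CC[C@]12C | intermediate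
26 | 11-[(6,8-dimethoxy-2-oxo-2H-chromen-7-yl)oxy]-6-(trimethylsilyloxy)-5α-H,9β-H-drim-6-en-3α-yl 3-methylbutanoate (C8 open: both epimers; not isolated) | COc1cc2ccc(=O)oc2c(OC)c1OC[C@@H]1C(C)C=C(O[Si](C)(C)C)[C@H]2C(C)(C)[C@H](OC(=O)CC(C)C)CC[C@]12C | intermediate
27 | (3R,5R,9R,10R)-11-[(6,8-dimethoxy-2-oxo-2H-chromen-7-yl)oxy]-6-oxo-9β-H-drim-7-en-3α-yl 3-methylbutanoate (CNP0279705.1) | COc1cc2ccc(=O)oc2c(OC)c1OC[C@@H]1C(C)=CC(=O)[C@H]2C(C)(C)[C@H](OC(=O)CC(C)C)CC[C@]12C | target

## Step count and least certain steps

Total: 18 steps. Longest linear sequence: 18 steps (from 1 and 2 to 27); 5 enters at step 2 and 24 at step 17.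

Step 5 (key step). What may go wrong: closure of a six-membered ring by an enolisable aliphatic aldehyde is slower than the five-membered cases. Aldol or benzoin-type oligomerisation, or consumption of the carbene by the dienone, may therefore outrun cyclisation, and a looser transition state may weaken the discrimination between the two enone arms. Fallback, from 9 back to 10: exchange the acyl anion equivalent for a nitronate. NaBH4 at –78 °C reduces only the aldehyde to 4-(4-hydroxybutyl)-4-methylcyclohexa-2,5-dien-1-one F1. I2/PPh3/imidazole gives the iodide F2, and NaNO2 in DMF gives the nitroalkane F3. A bifunctional cinchona-derived thiourea base then mediates the desymmetrising intramolecular Michael addition of the nitronate to one enone arm, giving the cis-fused nitro ketone F4. An oxidative Nef reaction (KOt-Bu, then dimethyldioxirane) turns C6–NO2 into the ketone of 10.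

Step 14. What may go wrong: attack at the unhindered α-terminus C7 instead of the γ-terminus C9 (which adjoins the quaternary C10), incomplete facial selectivity at C9, or, already in step 13, silylation after loss of H5 in place of H9. Fallback, from 18 back to 23 (it replaces steps 13 to 16): transpose the enone so that C9 becomes the kinetic α′-position.
- Nucleophilic epoxidation (t-BuOOH, DBU) gives the epoxy ketone F5.
- Wharton rearrangement (N2H4·H2O, AcOH, MeOH) gives the allylic alcohol F6.
- MnO2 gives the 6-en-8-one F7.
- The lithium enolate (LiN(i-Pr)2, THF, –78 °C) is alkylated with benzyl chloromethyl ether at C9, axially and anti to the C10 methyl group, giving F8.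
- MeLi/CeCl3 adds to C8 to give the tertiary allylic alcohol F9.
- Oxidative 1,3-transposition with pyridinium chlorochromate, [C5H5NH][CrO3Cl], gives the 8-methyl-7-en-6-one F10.
- Hydrogenation over Pd/C saturates C7=C8 and cleaves the benzyl ether, arriving at 23.

Step 9. What may go wrong: the cis-decalin 13 is conformationally mobile. In the chair–chair form that places the 4α-methyl group axial, the bulky hydride could enter from the α side, so facial selectivity may be poor or inverted. Fallback, from 13 back to 17: reduce in the trans series, where equatorial attack of bulky hydrides on 4,4-dimethyl-3-ketones is well precedented. Hydrolysis of the ketal (2 M HCl, THF) and equilibration of C5 (NaOMe, MeOH) gives the trans-dione F11, any cis isomer being resubjected. Li[HB(s-Bu)3] at –78 °C then reduces C3 to the hydroxy ketone F12; the C6 carbonyl is screened on its β face by the two syn-axial methyl groups and should be spared. Acylation as in step 10 gives 17. If the wrong C3 epimer forms in the main line, it can be reoxidised and sent down this path.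

Step 17. What may go wrong: substitution may be slow because a β-branched primary alcohol must meet a phenol flanked by two methoxy groups. The activated alcohol may then be captured by the reduced azodicarboxylate or by the ketone oxygen. Fallback, from 23 back to 25: pre-form the leaving group. Tf2O/2,6-lutidine at –78 °C gives the primary triflate F13, which is displaced by the cesium phenoxide of 24 (Cs2CO3, MeCN, 0 °C). On the saturated ketone there is no acidic C9–H to divert this into elimination.

## Further compounds

F1 | step 5 | 4-(4-hydroxybutyl)-4-methylcyclohexa-2,5-dien-1-one | CC1(CCCCO)C=CC(=O)C=C1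
F2 | step 5 | 4-(4-iodobutyl)-4-methylcyclohexa-2,5-dien-1-one | CC1(CCCCI)C=CC(=O)C=C1
F3 | step 5 | 4-methyl-4-(4-nitrobutyl)cyclohexa-2,5-dien-1-one | CC1(CCCC[N+](=O)[O-])C=CC(=O)C=C1
F4 | step 5 | 6-nitro-5β-H-11,12,13,14-tetranordrim-1-en-3-one (cis-fused; C6 open: both epimers) | C1CCC([N+](=O)[O-])[C@@H]2CC(=O)C=C[C@]12C
F5 | step 14 | 7α,8α-epoxy-6-oxo-5α-H-11,12-dinordriman-3α-yl 3-methylbutanoate | C1[C@@H]3O[C@@H]3C(=O)[C@H]2C(C)(C)[C@H](OC(=O)CC(C)C)CC[C@]12C
F6 | step 14 | 8α-hydroxy-5α-H-11,12-dinordrim-6-en-3α-yl 3-methylbutanoate | C1[C@H](O)C=C[C@H]2C(C)(C)[C@H](OC(=O)CC(C)C)CC[C@]12C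
F7 | step 14 | 8-oxo-5α-H-11,12-dinordrim-6-en-3α-yl 3-methylbutanoate | C1C(=O)C=C[C@H]2C(C)(C)[C@H](OC(=O)CC(C)C)CC[C@]12C
F8 | step 14 | 11-benzyloxy-8-oxo-5α-H,9β-H-12-nordrim-6-en-3α-yl 3-methylbutanoate | c1ccccc1COC[C@@H]1C(=O)C=C[C@H]2C(C)(C)[C@H](OC(=O)CC(C)C)CC[C@]12C
F9 | step 14 | 11-benzyloxy-8-hydroxy-5α-H,9β-H-drim-6-en-3α-yl 3-methylbutanoate (C8 open) | c1ccccc1COC[C@@H]1C(C)(O)C=C[C@H]2C(C)(C)[C@H](OC(=O)CC(C)C)CC[C@]12C
F10 | step 14 | 11-benzyloxy-6-oxo-5α-H,9β-H-drim-7-en-3α-yl 3-methylbutanoate | c1ccccc1COC[C@@H]1C(C)=CC(=O)[C@H]2C(C)(C)[C@H](OC(=O)CC(C)C)CC[C@]12C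
F11 | step 9 | 5α-H-11,12-dinordrimane-3,6-dione (trans-fused) | C1CCC(=O)[C@H]2C(C)(C)C(=O)CC[C@]12C
F12 | step 9 | 3α-hydroxy-5α-H-11,12-dinordriman-6-one (trans-fused) | C1CCC(=O)[C@H]2C(C)(C)[C@H](O)CC[C@]12C
F13 | step 17 | 6-oxo-11-(trifluoromethanesulfonyloxy)-5α-H,9β-H-driman-3α-yl 3-methylbutanoate (C8 open: both epimers) | O=S(=O)(OC[C@@H]1C(C)CC(=O)[C@H]2C(C)(C)[C@H](OC(=O)CC(C)C)CC[C@]12C)C(F)(F)F
A1 | alternative 1 | (4R)-4-benzyl-3-[(2Z,6R,8Z,10E)-3,7,7-trimethyl-6-(3-methylbutanoyloxy)-9-(triisopropylsilyloxy)dodeca-2,8,10-trienoyl]oxazolidin-2-one | O=C1OC[C@@H](Cc2ccccc2)N1C(=O)/C=C(/C)CC[C@@H](OC(=O)CC(C)C)C(C)(C)/C=C(O[Si](C(C)C)(C(C)C)C(C)C)/C=C/C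
A2 | alternative 1 | endo (cis-fused) cycloadduct: N-[3α-(3-methylbutanoyloxy)-6-(triisopropylsilyloxy)-5β-H,8β-H,9β-H-drim-6-en-11-oyl]-(4R)-4-benzyloxazolidin-2-one | O=C1OC[C@@H](Cc2ccccc2)N1C(=O)[C@@H]1[C@H](C)C=C(O[Si](C(C)C)(C(C)C)C(C)C)[C@@H]2C(C)(C)[C@H](OC(=O)CC(C)C)CC[C@]12C
A3 | alternative 2 | (3R)-1-iodo-4-methyl-4-[(4R)-2,4-dimethyl-6-oxocyclohex-1-en-1-yl]pentan-3-yl 3-methylbutanoate | ICC[C@@H](OC(=O)CC(C)C)C(C)(C)C1=C(C)C[C@@H](C)CC1=O
A4 | alternative 2 | 8β-methyl-6-oxo-5α-H-11-nordriman-3α-yl 3-methylbutanoate (trans-fused) | C1[C@@H](C)CC(=O)[C@H]2C(C)(C)[C@H](OC(=O)CC(C)C)CC[C@]12C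
A5 | alternative 3 | 7-{[(2Z,6E,10S)-10,11-epoxy-3,7,11-trimethyldodeca-2,6-dien-1-yl]oxy}-6,8-dimethoxy-2H-chromen-2-one | COc1cc2ccc(=O)oc2c(OC)c1OC/C=C(/C)CC/C=C(\C)CC[C@@H]1OC1(C)C
A6 | alternative 3 | 7-{[3β-hydroxy-5α-H,9β-H-drim-7-en-11-yl]oxy}-6,8-dimethoxy-2H-chromen-2-one | COc1cc2ccc(=O)oc2c(OC)c1OC[C@@H]1C(C)=CC[C@H]2C(C)(C)[C@@H](O)CC[C@]12C
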